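**Retrosynthetic overview**

1. Target 18 ⇐ exo-face reduction of the C6 ketone ⇐ Pinnick oxidation and acetal hydrolysis; side chain built on C9 aldehyde 12 by a zinc-catalysed methyl vinyl ketone aldol (C11) and a chelation-controlled MeMgBr addition (C13).
2. 12 ⇐ C9 ketone 9 by sulfur-ylide epoxidation, Meinwald rearrangement and epimerisation.
3. 9 (bridged δ-lactone plus bis-acetal tetrahydrofuran, both closed in one operation) ⇐ ozonolytic unzipping of the sacrificial cyclohexene of Diels–Alder adduct 5.
4. 5 ⇐ enantioselective Diels–Alder of 2,6-dimethylbenzoquinone (the carbocycle, bought) with the silyl dienol ether of mesityl oxide (sets C5 and C10, delivers C1–C4).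
5. Ring order: carbocycle from the quinone → temporary ring A (Diels–Alder) → ring A cleaved while the lactone and acetal rings close together → acetal ring opened before the last reduction.

Assumption: atoms carry seco-labdane labels (lactone C2(=O)–C1H2 on C10; carboxyl C3 on C4(CH3)2 on C5; ring C5–C10; side chain C11–C16; C17 on C8, C20 on C10), β is the ring face that carries the lactone bridge, and the two acetal carbons of 9–12, 14 and 15 are drawn as one diastereomer because their configuration is lost in step 8.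

**Route**

Step 1
Reactants: 1 mesityl oxide
Product: 3 tert-butyldimethyl(4-methylpenta-1,3-dien-2-yloxy)silane, via lithium dienolate 2 (not isolated)
Conditions: LiN(iPr)2, THF, −78 °C; tBuMe2SiCl, DMPU, −78 °C → rt
Reagents that add atoms: tert-butyldimethylsilyl chloride CC(C)(C)[Si](C)(C)Cl
Why: Kinetic deprotonation of the methyl ketone gives the cross-conjugated dienolate, and O-silylation (silyl enol ether formation) gives the 2-silyloxy diene without creating a stereocentre.

Step 2
Reactants: 3 silyloxy diene; 4 2,6-dimethyl-1,4-benzoquinone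
Product: 5 (4aS,8aR)-7-(tert-butyldimethylsilyloxy)-2,5,5,8a-tetramethyl-4a,5,8,8a-tetrahydronaphthalene-1,4-dione
Conditions: (S)-3,3-diphenyl-1-(2-methylphenyl)tetrahydro-1H,3H-pyrrolo[1,2-c][1,3,2]oxazaborole·HNTf2 (20 mol %), CH2Cl2, −78 → −40 °C
Reagents that add atoms: none
Why: In this chiral-Lewis-acid-catalysed Diels–Alder reaction the cation binds the less hindered quinone carbonyl, the CH2 terminus of the diene bonds to the methyl-bearing carbon (C10) and the gem-dimethyl terminus to the CH carbon (C5), suprafacial addition makes the new C1 and C4 bonds cis, and the catalyst face selection sets the absolute configuration (the antipodal catalyst is taken if a pilot run shows the opposite sense).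

Step 3
Reactants: 5 Diels–Alder adduct
Product: 9 lactone bis-acetal ketone, via silyl ester aldehyde 6 (not isolated), via seco acid aldehyde 7 (not isolated), via keto lactone aldehyde 8 (not isolated)
Conditions: O3, CH2Cl2/MeOH 4:1, −78 °C; Me2S, −78 → 0 °C; Et3N (0.3 equiv), 0 °C → rt; then HC(OMe)3, camphorsulfonic acid (0.5 equiv), MeOH, rt
Reagents that add atoms: ozone [O-][O+]=O; trimethyl orthoformate COC(OC)OC
Why: Ozonolysis cleaves only the electron-rich silyl enol ether of ring A to a C2 carboxyl and a C3 aldehyde, the acid then adds to the ene-dione by intramolecular oxa-Michael addition from the face of its tether so that C8 receives its oxygen cis to the C1 arm with the methyl trans, and acetalization of the resulting γ-keto aldehyde closes the bis-acetal tetrahydrofuran, which blocks retro-Michael loss of the lactone and leaves C9 as the only free ketone.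

Step 4
Reactants: 9 lactone bis-acetal ketone
Product: 10 C9 spiro-epoxide
Conditions: Me3S+ I−, KN(SiMe3)2, THF, −10 → 0 °C
Reagents that add atoms: trimethylsulfonium iodide C[S+](C)C.[I-]
Why: In this Corey–Chaykovsky epoxidation the small sulfonium ylide adds to the non-enolisable C9 ketone from the lactone face, and the configuration of the spiro centre is irrelevant because it is erased in step 5.

Step 5
Reactants: 10 spiro-epoxide
Product: 12 C9β-carbaldehyde, via C9-epimeric carbaldehyde 11 (not isolated)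
Conditions: MeAl(OC6H2-4-Br-2,6-tBu2)2 (10 mol %), CH2Cl2, −40 °C; then DBU (0.2 equiv), rt
Reagents that add atoms: none
Why: Meinwald rearrangement (opening of the tertiary C9–O bond and 1,2-hydride shift) gives the C9 carbaldehyde, and base equilibration places the formyl group on the β face syn to the lactone bridge, because the α position is a flagpole site facing the C6 acetal carbon.

Step 6
Reactants: 12 C9β-carbaldehyde; 13 methyl vinyl ketone
Product: 14 (11S)-hydroxy enone
Conditions: Et2Zn (20 mol %), (R,R)-ProPhenol ligand [2,6-bis{[(R)-2-(hydroxydiphenylmethyl)pyrrolidin-1-yl]methyl}-4-methylphenol] (10 mol %), 4 Å sieves, THF, 0 °C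
Reagents that add atoms: none
Why: This direct catalytic asymmetric aldol addition (dinuclear zinc ProPhenol catalysis) joins the methyl group of methyl vinyl ketone to the α-branched aldehyde, and the chiral catalyst selects the carbonyl face that gives 11S.

Step 7
Reactants: 14 (11S)-hydroxy enone
Product: 15 (11S,13R)-diol
Conditions: MeMgBr (2.5 equiv), CH2Cl2/Et2O, −78 °C; cold NH4Cl quench
Reagents that add atoms: methylmagnesium bromide C[Mg]Br
Why: In this chelation-controlled Grignard 1,2-addition the magnesium alkoxide of the C11 hydroxyl chelates the enone carbonyl in a six-membered ring and methyl adds anti to the C11 substituent, which gives the 1,3-syn diol (13R).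

Step 8
Reactants: 15 (11S,13R)-diol
Product: 16 keto aldehyde diol
Conditions: AcOH/THF/H2O 3:1:1, 30 °C
Reagents that add atoms: water O
Why: Acid-catalysed acetal hydrolysis returns the C3 aldehyde and the C6 ketone under conditions mild enough for the tertiary allylic alcohol and the lactone, and no stereocentre changes.

Step 9
Reactants: 16 keto aldehyde diol
Product: 17 keto acid
Conditions: NaClO2, NaH2PO4, 2-methylbut-2-ene, t-BuOH/H2O, 0 °C
Reagents that add atoms: sodium chlorite [Na+].[O-]Cl=O
Why: Pinnick oxidation converts the non-enolisable aldehyde to the C3 acid while the alkene additive scavenges hypochlorous acid, so the vinyl group and the ketone survive.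

Step 10
Reactants: 17 keto acid
Product: 18 target CNP0297019.1
Conditions: NaBH4, CeCl3·7H2O, MeOH, −78 °C; AcOH quench at −78 °C; pH 5 phosphate work-up
Reagents that add atoms: none
Why: In this Luche-type borohydride reduction hydride reaches the C6 ketone only from the exo (α) face because the β face is covered by the lactone bridge, which gives the 6β (6R) alcohol, while the carboxylate is inert and the cold acidic quench limits acyl migration.

**Compound list**

1 | 4-methylpent-3-en-2-one (mesityl oxide) | CC(=O)C=C(C)C | starting material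
2 | lithium 4-methylpenta-1,3-dien-2-olate | [Li+].[O-]C(=C)C=C(C)C | intermediate (not isolated)
3 | tert-butyldimethyl(4-methylpenta-1,3-dien-2-yloxy)silane | C=C(O[Si](C)(C)C(C)(C)C)C=C(C)C | intermediate
4 | 2,6-dimethyl-1,4-benzoquinone | CC1=CC(=O)C=C(C)C1=O | starting material
5 | (4aS,8aR)-7-(tert-butyldimethylsilyloxy)-2,5,5,8a-tetramethyl-4a,5,8,8a-tetrahydronaphthalene-1,4-dione; cis ring fusion | C[C@@]12CC(O[Si](C)(C)C(C)(C)C)=CC(C)(C)[C@@H]1C(=O)C=C(C)C2=O | intermediate
6 | tert-butyldimethylsilyl 2-[1,3-dimethyl-6-(2-methyl-1-oxopropan-2-yl)-2,5-dioxocyclohex-3-en-1-yl]acetate; acetate arm and oxopropanyl arm cis, C10 methyl trans to both | C[C@@]1(CC(=O)O[Si](C)(C)C(C)(C)C)[C@H](C(C)(C)C=O)C(=O)C=C(C)C1=O | intermediate (not isolated)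
7 | 2-[1,3-dimethyl-6-(2-methyl-1-oxopropan-2-yl)-2,5-dioxocyclohex-3-en-1-yl]acetic acid; configuration as in 6 | C[C@@]1(CC(=O)O)[C@H](C(C)(C)C=O)C(=O)C=C(C)C1=O | intermediate (not isolated)
8 | 2-(1,5-dimethyl-3,7,9-trioxo-2-oxabicyclo[3.3.1]nonan-6-yl)-2-methylpropanal; 6-substituent on the β face (C5β) | O=C1[C@]2(C)CC(=O)O[C@@]1(C)CC(=O)[C@H]2C(C)(C)C=O | intermediate (not isolated)
9 | lactone bis-acetal ketone: 8 with C3 and C6 joined through one oxygen as a cis-fused 2,5-dimethoxytetrahydrofuran (ring oxygen β at C6, the two methoxy groups trans), C9 ketone free | O=C1[C@]2(C)CC(=O)O[C@@]1(C)C[C@@]3(OC)O[C@@H](OC)C(C)(C)[C@@H]23 | intermediate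
10 | C9 spiro-epoxide of 9: oxirane CH2 (C11) β, oxirane oxygen α | C1O[C@]12[C@]3(C)CC(=O)O[C@@]2(C)C[C@@]4(OC)O[C@@H](OC)C(C)(C)[C@@H]34 | intermediate
11 | C9-epimeric carbaldehyde: formyl α (anti to the lactone bridge) on the lactone bis-acetal core | O=C[C@H]1[C@]2(C)CC(=O)O[C@@]1(C)C[C@@]3(OC)O[C@@H](OC)C(C)(C)[C@@H]23 | intermediate (not isolated)
12 | C9β-carbaldehyde: formyl syn to the lactone bridge, H9 α | O=C[C@@H]1[C@]2(C)CC(=O)O[C@@]1(C)C[C@@]3(OC)O[C@@H](OC)C(C)(C)[C@@H]23 | intermediate
13 | but-3-en-2-one (methyl vinyl ketone) | CC(=O)C=C | starting material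
14 | (11S)-hydroxy enone: C9β–CH(OH)–CH2–C(=O)–CH=CH2 on the lactone bis-acetal core | C=CC(=O)C[C@H](O)[C@@H]1[C@]2(C)CC(=O)O[C@@]1(C)C[C@@]3(OC)O[C@@H](OC)C(C)(C)[C@@H]23 | intermediate
15 | (11S,13R)-diol: C9β–CH(OH)–CH2–C(CH3)(OH)–CH=CH2 on the lactone bis-acetal core | C=C[C@](C)(O)C[C@H](O)[C@@H]1[C@]2(C)CC(=O)O[C@@]1(C)C[C@@]3(OC)O[C@@H](OC)C(C)(C)[C@@H]23 | intermediate
16 | 2-[9-((1S,3R)-1,3-dihydroxy-3-methylpent-4-enyl)-1,5-dimethyl-3,7-dioxo-2-oxabicyclo[3.3.1]nonan-6-yl]-2-methylpropanal; C5β, C9β | C=C[C@](C)(O)C[C@H](O)[C@@H]1[C@]2(C)CC(=O)O[C@@]1(C)CC(=O)[C@H]2C(C)(C)C=O | intermediate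
17 | 2-[9-((1S,3R)-1,3-dihydroxy-3-methylpent-4-enyl)-1,5-dimethyl-3,7-dioxo-2-oxabicyclo[3.3.1]nonan-6-yl]-2-methylpropanoic acid; C5β, C9β | C=C[C@](C)(O)C[C@H](O)[C@@H]1[C@]2(C)CC(=O)O[C@@]1(C)CC(=O)[C@H]2C(C)(C)C(=O)O | intermediate
18 | 2-[(1S,5R,6R,7R,9S)-9-[(1S,3R)-1,3-dihydroxy-3-methylpent-4-en-1-yl]-7-hydroxy-1,5-dimethyl-3-oxo-2-oxabicyclo[3.3.1]nonan-6-yl]-2-methylpropanoic acid (CNP0297019.1; 5R,6R,8S,9S,10R,11S,13R in the atom labels used here) | C=C[C@](C)(O)C[C@H](O)[C@@H]1[C@]2(C)CC(=O)O[C@@]1(C)C[C@@H](O)[C@H]2C(C)(C)C(=O)O | target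

**Step count and risks**

Total step count: 10. Longest linear sequence: 10 steps (1 → 18).

The three steps most likely to fail:

Step 2. The diene carries a (Z)-methyl group at its reacting terminus, which slows the cycloaddition, and the enantioselectivity with this diene is untested. The fallback sets out from 3 and 4 and comes back at 5. The adduct is made as the racemate with MeAlCl2 (1.0 equiv, CH2Cl2, −78 °C). The enantiomers are then separated by preparative supercritical-fluid chromatography on an amylose tris(3,5-dimethylphenylcarbamate) phase. The unwanted (4aR,8aS)-adduct F1 is discarded and 5 enters step 3.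

Step 3. The conjugate addition creates a tertiary ester and is reversible, and acetalization at the hindered C6 ketone must outrun retro-Michael opening and methanolysis in the same flask. The fallback sets out from 5 and comes back at 17, so step 9 is skipped.
- The sequence is stopped after the triethylamine stage and keto lactone aldehyde 8 is isolated.
- Pinnick oxidation (NaClO2, NaH2PO4, 2-methylbut-2-ene) gives the trioxo acid F2.
- Camphorsulfonic acid and HC(OMe)3 in MeOH close the γ-keto acid to the methyl pseudoester F3, which protects the C6 ketone and the C3 carboxyl in one ring.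
- F3 is taken through the conditions of steps 4 to 7. This gives the pseudoester spiro-epoxide F4, the pseudoester C9-epimeric carbaldehyde F5 (not isolated), the pseudoester C9β-carbaldehyde F6, the pseudoester hydroxy enone F7 and the pseudoester diol F8.
- AcOH/THF/H2O then hydrolyses the pseudoester of F8 to keto acid 17.

Step 6. The aldehyde sits between two quaternary carbons, the catalyst may be mismatched with the substrate, and the β-hydroxy enone can dehydrate. The 1,3-induction of step 7 is also only moderate. The fallback sets out from 12 and comes back at 15, replacing steps 6 and 7.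
- Brown methallylboration with Ipc2B(CH2C(CH3)=CH2) (the enantiomer that gives 11S; Et2O, −78 °C, NaBO3 work-up) gives the methallyl carbinol F9.
- Hydroxyl-directed epoxidation (VO(acac)2, t-BuOOH, CH2Cl2, 0 °C) gives the 1,3-syn epoxy alcohol F10.
- Excess dimethylsulfonium methylide (Me3S+ I−, n-BuLi, THF, −10 °C) opens F10 at its CH2 and eliminates to the vinyl carbinol 15.

**Further compounds**

F1 | step 2 | (4aR,8aS)-7-(tert-butyldimethylsilyloxy)-2,5,5,8a-tetramethyl-4a,5,8,8a-tetrahydronaphthalene-1,4-dione (enantiomer of 5) | C[C@]12CC(O[Si](C)(C)C(C)(C)C)=CC(C)(C)[C@H]1C(=O)C=C(C)C2=O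
F2 | step 3 | 2-(1,5-dimethyl-3,7,9-trioxo-2-oxabicyclo[3.3.1]nonan-6-yl)-2-methylpropanoic acid; C5β | O=C1[C@]2(C)CC(=O)O[C@@]1(C)CC(=O)[C@H]2C(C)(C)C(=O)O
F3 | step 3 | methyl pseudoester of F2: C3 carboxyl closed onto C6 as a cis-fused 5-methoxy-γ-lactone (ring oxygen β, methoxy α at C6), C9 ketone free | O=C1[C@]2(C)CC(=O)O[C@@]1(C)C[C@@]3(OC)OC(=O)C(C)(C)[C@@H]23
F4 | step 3 | pseudoester C9 spiro-epoxide (oxirane CH2 β) | C1O[C@]12[C@]3(C)CC(=O)O[C@@]2(C)C[C@@]4(OC)OC(=O)C(C)(C)[C@@H]34
F5 | step 3 | pseudoester C9-epimeric carbaldehyde (formyl α) | O=C[C@H]1[C@]2(C)CC(=O)O[C@@]1(C)C[C@@]3(OC)OC(=O)C(C)(C)[C@@H]23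
F6 | step 3 | pseudoester C9β-carbaldehyde | O=C[C@@H]1[C@]2(C)CC(=O)O[C@@]1(C)C[C@@]3(OC)OC(=O)C(C)(C)[C@@H]23
F7 | step 3 | pseudoester (11S)-hydroxy enone | C=CC(=O)C[C@H](O)[C@@H]1[C@]2(C)CC(=O)O[C@@]1(C)C[C@@]3(OC)OC(=O)C(C)(C)[C@@H]23
F8 | step 3 | pseudoester (11S,13R)-diol | C=C[C@](C)(O)C[C@H](O)[C@@H]1[C@]2(C)CC(=O)O[C@@]1(C)C[C@@]3(OC)OC(=O)C(C)(C)[C@@H]23
F9 | step 6 | (11S)-methallyl carbinol: C9β–CH(OH)–CH2–C(CH3)=CH2 on the lactone bis-acetal core | C=C(C)C[C@H](O)[C@@H]1[C@]2(C)CC(=O)O[C@@]1(C)C[C@@]3(OC)O[C@@H](OC)C(C)(C)[C@@H]23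
F10 | step 6 | (11S,13R)-epoxy alcohol: C9β–CH(OH)–CH2–(2-methyloxiran-2-yl) on the lactone bis-acetal core | C[C@]1(CO1)C[C@H](O)[C@@H]2[C@]3(C)CC(=O)O[C@@]2(C)C[C@@]4(OC)O[C@@H](OC)C(C)(C)[C@@H]34
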